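The cyclopentane (ring B, C1–C5 in spiro[4.5]decane numbering) is cut at C1–C5 and C2–C3. The plan exploits the side-chain ketone. C5′ lies four atoms from C2, so a temporary C2–C5′ bond turns C1, C2 and the chain C2′–C5′ into (R)-4-methylcyclohex-2-enone. In one operation, hydrogen-atom transfer to a cyclohexenyl aldehyde makes a tertiary radical at spiro carbon C5 of ring A. This radical adds to the enone β-carbon, and the resulting enolate closes on the aldehyde carbon C3. The step unites two chiral fragments and sets four stereocentres. Isopropyl addition and Grob fragmentation then erase the temporary ring and the C3 oxygen together.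

Key step: step 7

Remark on locants: the text uses the spiro[4.5]decane numbering of the target. C1 is the CH with the side chain, C2 and C3 are CH2, C4 is CHCH3, C5 is the spiro carbon, C6 is CH2, C7 is CHOH, C8 is C–CO2Me, C9 is =CH and C10 is CH2. The side chain C1′–C7′ is numbered as 6-methyl-5-oxoheptan-2-yl. Ring A is the six-membered ring and ring B the five-membered ring.

Assumption: the sense of induction of BINAPHOS with a 1-vinylcyclohexene is taken to parallel that known for vinylarenes, so the (R,S) ligand is assigned to the (R)-aldehyde.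

Step 1
Reactants: 1 1,4-dioxaspiro[4.5]decan-7-one
Product: 2 1,4-dioxaspiro[4.5]dec-7-en-7-yl trifluoromethanesulfonate
Conditions: LDA, THF, −78 °C; PhNTf2, −78 → 25 °C
Reagents that add atoms: N-phenylbis(trifluoromethanesulfonimide), O=S(=O)(N(c1ccccc1)S(=O)(=O)C(F)(F)F)C(F)(F)F
Why: Kinetic enolate formation at the CH2 remote from the ketal, followed by O-sulfonylation (enol triflate synthesis), should give the triflate; no stereocentre is formed.

Step 2
Reactants: 2 1,4-dioxaspiro[4.5]dec-7-en-7-yl trifluoromethanesulfonate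
Product: 3 7-ethenyl-1,4-dioxaspiro[4.5]dec-7-ene
Conditions: Bu3SnCH=CH2, Pd(PPh3)4 (cat.), LiCl, THF, reflux
Reagents that add atoms: tributyl(vinyl)stannane, C=C[Sn](CCCC)(CCCC)CCCC
Why: Stille coupling of an enol triflate with a vinylstannane should give the 1-vinylcyclohexene and leave the ketal untouched.

Step 3
Reactants: 3 7-ethenyl-1,4-dioxaspiro[4.5]dec-7-ene
Product: 4 (2R)-2-(1,4-dioxaspiro[4.5]dec-7-en-7-yl)propanal
Conditions: Rh(acac)(CO)2 (cat.), (R,S)-BINAPHOS (cat.), CO/H2 (1:1, 20 atm), benzene, 35 °C; used at once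
Reagents that add atoms: carbon monoxide, [C-]#[O+]
Why: Asymmetric hydroformylation of a 1-vinylcycloalkene runs through an η3-allyl rhodium species and places the formyl group on the internal vinyl carbon, the chiral phosphine-phosphite ligand setting the (R) centre (future C4).

Step 4
Reactants: 5 (R)-(+)-pulegone
Product: 6 (3R)-3-methyl-6-(propan-2-ylidene)cyclohex-1-en-1-yl trifluoromethanesulfonate
Conditions: LDA, THF, −78 °C; PhNTf2, −78 → 0 °C
Reagents that add atoms: N-phenylbis(trifluoromethanesulfonimide), O=S(=O)(N(c1ccccc1)S(=O)(=O)C(F)(F)F)C(F)(F)F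
Why: Kinetic deprotonation at the ring CH2 gives the cross-conjugated enolate, which is O-sulfonylated (enol triflate synthesis); the methyl-bearing stereocentre is not touched.

Step 5
Reactants: 6 (3R)-3-methyl-6-(propan-2-ylidene)cyclohex-1-en-1-yl trifluoromethanesulfonate
Product: 7 (3R)-3-methyl-6-oxocyclohex-1-en-1-yl trifluoromethanesulfonate
Conditions: O3 (titrated), CH2Cl2/MeOH, −78 °C; Me2S
Reagents that add atoms: ozone, [O-][O+]=O
Why: Ozonolysis should select the electron-rich tetrasubstituted exocyclic alkene over the triflate-bearing alkene, and reductive work-up gives the ketone.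

Step 6
Reactants: 7 (3R)-3-methyl-6-oxocyclohex-1-en-1-yl trifluoromethanesulfonate
Product: 8 (4R)-4-methylcyclohex-2-en-1-one
Conditions: Pd(OAc)2 (cat.), PPh3, HCO2H, Et3N, DMF, 60 °C
Reagents that add atoms: none
Why: Palladium-catalysed formate reduction of the vinyl triflate replaces OTf by H and leaves the γ-stereocentre in place.

Step 7
Reactants: 4 (2R)-2-(1,4-dioxaspiro[4.5]dec-7-en-7-yl)propanal; 8 (4R)-4-methylcyclohex-2-en-1-one
Product: 9 tricyclic aldol (3-hydroxy-2,7-dimethyl-octahydroinden-4-one spiro-joined at its C1 to C7 of 1,4-dioxaspiro[4.5]decane; cis ring fusion, 7-methyl trans to the spiro carbon, 3-OH trans to the carbonyl carbon and cis to the 2-methyl)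
Conditions: Fe(acac)3 (0.3 equiv), PhSiH3, EtOH/ClCH2CH2Cl, 25 °C, excess 8, slow addition of 4
Reagents that add atoms: none
Why: An iron hydride formed from Fe(acac)3 and PhSiH3 transfers a hydrogen atom to the CH end of the electron-rich trisubstituted alkene of 4 (not to the electron-poor alkene of 8), the tertiary C5 radical adds to the β-carbon of 8 (Giese addition, C1–C5 bond), divalent iron reduces the α-keto radical to an iron enolate, and this enolate attacks the pendant aldehyde (C2–C3 bond) before ethanol protonates it. The closest known reaction type is the hydrogen-atom-transfer-initiated reductive olefin coupling run as a radical-polar crossover annulation (conjugate addition, then aldol) between an alkenyl aldehyde and a cyclic enone. Only ring B closes, by a 5-(enolexo)-exo-trig aldol, and the three-atom tether forces a cis ring fusion, which fixes C2. C1 is set by attack anti to the neighbouring methyl group of 8, C5 by steric pairing in the staggered transition state (the bulky CH2 arm next to the dioxolane takes the face of the small C4 methyl and of C1–H, the slim CH2CH2 arm takes the face of C2′), and C3 by the closed, metal-bridged aldol transition state that turns the aldehyde oxygen outward, trans to C5′; C4 comes unchanged from 4. The step needs cross-coupling to beat homo-coupling and ring closure to beat protonation, and the polarity match of a nucleophilic tertiary radical with the enone, the excess of 8 and the proximity of the aldehyde should secure both.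

Step 8
Reactants: 9 tricyclic aldol
Product: 10 tricyclic 1,3-diol (isopropyl carbinol at C5′, either epimer)
Conditions: iPrMgCl (3 equiv), LaCl3·2LiCl, THF, −20 → 0 °C
Reagents that add atoms: isopropylmagnesium chloride, CC(C)[Mg]Cl
Why: LaCl3-promoted Grignard 1,2-addition favours carbonyl attack over enolisation and retro-aldol cleavage, and the configuration of the new carbinol carbon C5′ is irrelevant because it returns to sp2 in step 9.

Step 9
Reactants: 10 tricyclic 1,3-diol
Product: 13 (1S,4S,5S)-4-methyl-1-[(2R)-6-methyl-5-oxoheptan-2-yl]spiro[4.5]dec-2-en-7-one, via monomesylate 11 (not isolated), via ketal ketone 12 (not isolated)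
Conditions: MsCl, Et3N, THF, 0 °C; KOtBu, 0 → 25 °C; then 1 M HCl, 25 °C
Reagents that add atoms: water, O (oxygen of the C7 ketone); methanesulfonyl chloride, CS(=O)(=O)Cl (atoms only in 11)
Why: The secondary hydroxyl is mesylated selectively, and the potassium alkoxide of the tertiary alcohol triggers a Grob fragmentation across O–C5′–C2–C3–OMs (the C2–C5′ and C3–O bonds are trans on ring B and can become antiperiplanar), which releases the isopropyl ketone and the C2=C3 alkene, while the acidic work-up hydrolyses the dioxolane and no stereocentre of the target is touched.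

Step 10
Reactants: 13 (1S,4S,5S)-4-methyl-1-[(2R)-6-methyl-5-oxoheptan-2-yl]spiro[4.5]dec-2-en-7-one
Product: 14 (1R,4S,5S)-4-methyl-1-[(2R)-6-methyl-5-oxoheptan-2-yl]spiro[4.5]decan-7-one
Conditions: H2 (1 atm), RhCl(PPh3)3 (cat.), benzene/EtOH, 25 °C
Reagents that add atoms: none
Why: Homogeneous hydrogenation saturates the cis-disubstituted cyclopentene without the double-bond migration that could scramble the allylic centres C1 and C4, and it leaves both ketones alone.

Step 11
Reactants: 14 (1R,4S,5S)-4-methyl-1-[(2R)-6-methyl-5-oxoheptan-2-yl]spiro[4.5]decan-7-one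
Product: 16 methyl (1R,4S,5S)-4-methyl-1-[(2R)-6-methyl-5-oxoheptan-2-yl]-7-oxospiro[4.5]decane-8-carboxylate (C8 epimers and enol), via pyrrolidine enamine 15 (not isolated)
Conditions: pyrrolidine, TsOH (cat.), toluene, reflux (−H2O); ClCO2Me, 0 → 80 °C; then aq. AcOH/NaOAc
Reagents that add atoms: methyl chloroformate, COC(=O)Cl; water, O (oxygen of the C7 ketone); pyrrolidine, C1CCNC1 (atoms only in 15)
Why: In this Stork enamine acylation only the unhindered cyclohexanone condenses with pyrrolidine, the enamine forms toward C8 and away from the neopentyl C6, and C-acylation followed by hydrolysis gives the β-keto ester, whose C8 configuration is of no consequence.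

Step 12
Reactants: 16 methyl (1R,4S,5S)-4-methyl-1-[(2R)-6-methyl-5-oxoheptan-2-yl]-7-oxospiro[4.5]decane-8-carboxylate
Product: 18 methyl (1R,4S,5S)-4-methyl-1-[(2R)-6-methyl-5-oxoheptan-2-yl]-7-oxospiro[4.5]dec-8-ene-8-carboxylate, via 8-phenylselanyl keto ester 17 (not isolated)
Conditions: PhSeCl, pyridine, CH2Cl2, 0 °C; then 30% H2O2, 0 → 25 °C
Reagents that add atoms: benzeneselenenyl chloride, Cl[Se]c1ccccc1 (atoms only in 17)
Why: Selenenylation of the enolic β-keto ester at C8 and selenoxide syn-elimination, which can only take a C9 hydrogen, should give the 2-carbomethoxy enone, while the simple ketone does not react.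

Step 13
Reactants: 18 methyl (1R,4S,5S)-4-methyl-1-[(2R)-6-methyl-5-oxoheptan-2-yl]-7-oxospiro[4.5]dec-8-ene-8-carboxylate
Product: 19 methyl (1R,4S,5S,7S)-7-hydroxy-4-methyl-1-[(2R)-6-methyl-5-oxoheptan-2-yl]spiro[4.5]dec-8-ene-8-carboxylate (target)
Conditions: (R)-2-methyl-CBS-oxazaborolidine (0.3 equiv), catecholborane, toluene, −78 °C
Reagents that add atoms: none
Why: In the Corey-Bakshi-Shibata reduction the (R)-oxazaborolidine treats the fully substituted alkenyl carbon C8 as the large group and C6H2 as the small group and delivers hydride to give the (7S)-alcohol under reagent control, and at −78 °C catecholborane should spare the hindered isopropyl ketone and the ester.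

Compound list
1 | 1,4-dioxaspiro[4.5]decan-7-one | O=C1CCCC2(C1)OCCO2 | starting material
2 | 1,4-dioxaspiro[4.5]dec-7-en-7-yl trifluoromethanesulfonate | O=S(=O)(OC1=CCCC2(C1)OCCO2)C(F)(F)F | intermediate
3 | 7-ethenyl-1,4-dioxaspiro[4.5]dec-7-ene | C=CC1=CCCC2(C1)OCCO2 | intermediate
4 | (2R)-2-(1,4-dioxaspiro[4.5]dec-7-en-7-yl)propanal | O=C[C@H](C)C1=CCCC2(C1)OCCO2 | intermediate
5 | (R)-(+)-pulegone | C[C@@H]1CCC(=C(C)C)C(=O)C1 | starting material
6 | (3R)-3-methyl-6-(propan-2-ylidene)cyclohex-1-en-1-yl trifluoromethanesulfonate | C[C@@H]1CCC(=C(C)C)C(OS(=O)(=O)C(F)(F)F)=C1 | intermediate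
7 | (3R)-3-methyl-6-oxocyclohex-1-en-1-yl trifluoromethanesulfonate | C[C@@H]1CCC(=O)C(OS(=O)(=O)C(F)(F)F)=C1 | intermediate
8 | (4R)-4-methylcyclohex-2-en-1-one | C[C@@H]1CCC(=O)C=C1 | intermediate
9 | tricyclic aldol (cis-fused hydrindanone, spiro-joined to the ketal ring) | C1CC[C@@]2(CC13OCCO3)[C@H]4[C@H](C)CCC(=O)[C@H]4[C@H](O)[C@@H]2C | intermediate
10 | tricyclic 1,3-diol (isopropyl carbinol, either epimer at C5′) | C1CC[C@@]2(CC13OCCO3)[C@H]4[C@H](C)CCC(O)(C(C)C)[C@H]4[C@H](O)[C@@H]2C | intermediate
11 | monomesylate of 10 (secondary OMs) | C1CC[C@@]2(CC13OCCO3)[C@H]4[C@H](C)CCC(O)(C(C)C)[C@H]4[C@H](OS(C)(=O)=O)[C@@H]2C | intermediate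
12 | ethylene ketal of 13 | C1CC[C@@]2(CC13OCCO3)[C@@H]([C@H](C)CCC(=O)C(C)C)C=C[C@@H]2C | intermediate
13 | (1S,4S,5S)-4-methyl-1-[(2R)-6-methyl-5-oxoheptan-2-yl]spiro[4.5]dec-2-en-7-one | C1CC[C@@]2(CC1=O)[C@@H]([C@H](C)CCC(=O)C(C)C)C=C[C@@H]2C | intermediate
14 | (1R,4S,5S)-4-methyl-1-[(2R)-6-methyl-5-oxoheptan-2-yl]spiro[4.5]decan-7-one | C1CC[C@@]2(CC1=O)[C@@H]([C@H](C)CCC(=O)C(C)C)CC[C@@H]2C | intermediate
15 | pyrrolidine enamine of 14 (C7=C8) | C=1CC[C@@]2(CC=1N3CCCC3)[C@@H]([C@H](C)CCC(=O)C(C)C)CC[C@@H]2C | intermediate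
16 | methyl (1R,4S,5S)-4-methyl-1-[(2R)-6-methyl-5-oxoheptan-2-yl]-7-oxospiro[4.5]decane-8-carboxylate | COC(=O)C1CC[C@@]2(CC1=O)[C@@H]([C@H](C)CCC(=O)C(C)C)CC[C@@H]2C | intermediate
17 | 8-phenylselanyl derivative of 16 | COC(=O)C1([Se]c3ccccc3)CC[C@@]2(CC1=O)[C@@H]([C@H](C)CCC(=O)C(C)C)CC[C@@H]2C | intermediate
18 | methyl (1R,4S,5S)-4-methyl-1-[(2R)-6-methyl-5-oxoheptan-2-yl]-7-oxospiro[4.5]dec-8-ene-8-carboxylate | COC(=O)C1=CC[C@@]2(CC1=O)[C@@H]([C@H](C)CCC(=O)C(C)C)CC[C@@H]2C | intermediate
19 | methyl (1R,4S,5S,7S)-7-hydroxy-4-methyl-1-[(2R)-6-methyl-5-oxoheptan-2-yl]spiro[4.5]dec-8-ene-8-carboxylate | COC(=O)C1=CC[C@@]2(C[C@@H]1O)[C@@H]([C@H](C)CCC(=O)C(C)C)CC[C@@H]2C | target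

Total step count: 13. Longest linear sequence: 10 steps (steps 1–3 or 4–6, then 7–13).

Steps most likely to fail

For step 7, several processes may go wrong:
- The tertiary radical may be quenched by hydrogen transfer, or it may add too slowly to the hindered β-carbon.
- The enolate may be protonated before it cyclises.
- The labile α-centre of 4 may epimerise.
- Facial selection at C5 may be weak.

The fallback separates the two bond formations with known chemistry. It sets out from 4, which is reduced at once with NaBH4 to the configurationally stable (2R)-2-(1,4-dioxaspiro[4.5]dec-7-en-7-yl)propan-1-ol F1. Iron-hydride reductive olefin coupling of this alcohol with 8 should give the keto alcohol F2. DMP oxidation then gives the keto aldehyde F3. A reversible base-mediated intramolecular aldol reaction (K2CO3, MeOH) closes ring B and comes back to the route at 9.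

For step 9, the tertiary alkoxide may displace the mesylate (oxetane formation). Simple elimination may also win if the C2–C5′ and C3–O bonds cannot become antiperiplanar. The fallback replaces the fragmentation by a retro-aldol cleavage and sets out from 10.
- DMP oxidises only the secondary alcohol, to the β-hydroxy ketone F4.
- Mild base (K2CO3, MeOH, 0 °C) cleaves the C2–C5′ bond to the cyclopentanone F5, which carries the free isopropyl ketone.
- TsNHNH2 condenses with the more accessible ring ketone to the tosylhydrazone F6.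
- Catecholborane followed by NaOAc reduces it to the ethylene ketal of 14 F7.
- Aqueous HCl comes back to the route at 14.

For step 13, reagent control may be eroded by the substrate, or the side-chain ketone may be reduced in competition. The fallback uses substrate control followed by inversion and sets out from 18. Luche reduction (NaBH4, CeCl3·7H2O, MeOH, −78 °C) should deliver hydride from the more open face, next to C1–H, to give the 7-epi alcohol F8. Mitsunobu reaction with 4-nitrobenzoic acid (PPh3, DIAD) inverts C7 to the 4-nitrobenzoate F9. K2CO3 in MeOH then comes back to the route at 19.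

Further compounds
F1 | step 7 | (2R)-2-(1,4-dioxaspiro[4.5]dec-7-en-7-yl)propan-1-ol | OC[C@H](C)C1=CCCC2(C1)OCCO2
F2 | step 7 | keto alcohol (conjugate adduct of F1 and 8) | OC[C@H](C)[C@@]1(CCCC2(C1)OCCO2)[C@@H]3CC(=O)CC[C@H]3C
F3 | step 7 | keto aldehyde (open form of 9) | O=C[C@H](C)[C@@]1(CCCC2(C1)OCCO2)[C@@H]3CC(=O)CC[C@H]3C
F4 | step 9 | β-hydroxy ketone (C3 ketone of 10) | C1CC[C@@]2(CC13OCCO3)[C@H]4[C@H](C)CCC(O)(C(C)C)[C@H]4C(=O)[C@@H]2C
F5 | step 9 | cyclopentanone with free side-chain ketone (C3 ketone, ketal at C7) | C1CC[C@@]2(CC13OCCO3)[C@@H]([C@H](C)CCC(=O)C(C)C)CC(=O)[C@@H]2C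
F6 | step 9 | C3 tosylhydrazone of F5 | C1CC[C@@]2(CC13OCCO3)[C@@H]([C@H](C)CCC(=O)C(C)C)CC(=NNS(=O)(=O)c5ccc(C)cc5)[C@@H]2C
F7 | step 9 | ethylene ketal of 14 | C1CC[C@@]2(CC13OCCO3)[C@@H]([C@H](C)CCC(=O)C(C)C)CC[C@@H]2C
F8 | step 13 | (7R)-epimer of 19 | COC(=O)C1=CC[C@@]2(C[C@H]1O)[C@@H]([C@H](C)CCC(=O)C(C)C)CC[C@@H]2C
F9 | step 13 | 4-nitrobenzoate of 19 | COC(=O)C1=CC[C@@]2(C[C@@H]1OC(=O)c3ccc(cc3)[N+](=O)[O-])[C@@H]([C@H](C)CCC(=O)C(C)C)CC[C@@H]2C
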